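## Retrosynthetic overview
1. The prenyl C=C is made last, by cross‑metathesis of a 3'‑allyl triol with 2‑methyl‑2‑butene. The prenyl group therefore never meets NBS, BuLi, Pd or acid.
2. Just before that, one acidic operation removes all three MOM ethers while the side chain is still an acid‑inert allyl group.
3. The C3–C1' bond is formed by base‑free Negishi coupling of a 3‑iodochromone with the B‑ring arylzinc.
4. Only one ring is built, the pyranone C ring, from 2,4‑dihydroxyacetophenone by enaminone formation and iodocyclisation before the coupling. Rings A and B are purchased arenes.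
5. B ring: 4‑methoxyresorcinol is bis‑MOM protected, then allylated by directed ortho‑metalation between the two OMOM groups, then brominated ortho/para to the OMOM groups.

Stereochemistry: piscisoflavone A is achiral. It has no stereocentres, and the prenyl alkene carries two identical methyl groups, so no stereocontrol is needed.
Assumption: 4‑methoxyresorcinol (CAS 6100‑60‑3) is purchased. It can also be made from isovanillin by Dakin oxidation.

## Route

**Step 1**
Reactants: 1, 2,4‑dihydroxyacetophenone
Product: 2, 1‑[2‑hydroxy‑4‑(methoxymethoxy)phenyl]ethan‑1‑one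
Conditions: MOMCl (1.1 equiv), K2CO3, acetone, 0 °C → rt
Reagents that add atoms: chloromethyl methyl ether, COCCl
Why: Selective O‑alkylation (MOM protection) works because the 2‑OH is hydrogen‑bonded to the ketone and unreactive, so only the 4‑OH is capped.

**Step 2**
Reactants: 2
Product: 3, (E)‑3‑(dimethylamino)‑1‑[2‑hydroxy‑4‑(methoxymethoxy)phenyl]prop‑2‑en‑1‑one
Conditions: DMF‑DMA (2.5 equiv), toluene, 95 °C, 3 h
Reagents that add atoms: N,N‑dimethylformamide dimethyl acetal, COC(OC)N(C)C
Why: Enaminone condensation of the methyl ketone with the formamide acetal supplies the future C2 carbon, with loss of 2 MeOH.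

**Step 3**
Reactants: 3
Product: 4, 3‑iodo‑7‑(methoxymethoxy)‑4H‑chromen‑4‑one
Conditions: I2 (1.5 equiv), pyridine, CHCl3, rt; Na2S2O3 work‑up
Reagents that add atoms: iodine, II
Why: In this Gammill‑type iodocyclisation, α‑iodination of the enaminone is followed by phenol addition and loss of Me2NH to close ring C, and the pyridine buffer keeps the MOM ether intact.

**Step 4**
Reactants: 5, 4‑methoxyresorcinol (4‑methoxybenzene‑1,3‑diol)
Product: 6, 1‑methoxy‑2,4‑bis(methoxymethoxy)benzene
Conditions: MOMCl (3 equiv), iPr2NEt (4 equiv), CH2Cl2, 0 °C → rt, N2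
Reagents that add atoms: chloromethyl methyl ether, COCCl
Why: Double MOM protection masks the oxidation‑prone phenols and installs two strong directing groups for the metalation.

**Step 5**
Reactants: 6
Product: 7, 1‑methoxy‑2,4‑bis(methoxymethoxy)‑3‑(prop‑2‑en‑1‑yl)benzene (allyl between the two OMOM groups)
Conditions: n‑BuLi (1.2 equiv), THF, 0 °C, 1 h; CuI (10 mol %), allyl bromide (1.5 equiv), −78 °C → rt
Reagents that add atoms: allyl bromide, C=CCBr
Why: Cooperative directed ortho‑metalation lithiates the C–H flanked by both OMOM groups (as 1,2,4‑trialkoxybenzenes do at C3), and allyl is used instead of prenyl because a terminal alkene tolerates the next steps.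

**Step 6**
Reactants: 7
Product: 8, 1‑bromo‑5‑methoxy‑2,4‑bis(methoxymethoxy)‑3‑(prop‑2‑en‑1‑yl)benzene
Conditions: NBS (1.05 equiv), dry MeCN, 0 °C → rt, dark
Reagents that add atoms: N‑bromosuccinimide, O=C1CCC(=O)N1Br
Why: Electrophilic aromatic bromination goes to the carbon ortho to one OMOM and para to the other (two O donors, against one for the position next to OMe), and the monosubstituted alkene is far less nucleophilic than the arene.

**Step 7**
Reactants: 8 (1.2 equiv) and 4 (1.0 equiv)
Product: 9, 3‑[5‑methoxy‑2,4‑bis(methoxymethoxy)‑3‑(prop‑2‑en‑1‑yl)phenyl]‑7‑(methoxymethoxy)‑4H‑chromen‑4‑one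
Conditions: 8, n‑BuLi (1.0 equiv vs 8), THF, −78 °C, 15 min; ZnCl2 (1.2 equiv, THF), −78 °C → rt; then 4, Pd(PPh3)4 (5 mol %), THF, rt → 45 °C
Reagents that add atoms: none (Br, I, Li and Zn are all lost)
Why: Br/Li exchange at −78 °C outruns allylic deprotonation, and the Negishi coupling of the mono‑ortho‑substituted arylzinc with the reactive vinylogous acyl iodide needs no base, so it avoids chromone ring opening, Heck reaction and allyl isomerisation.

**Step 8**
Reactants: 9
Product: 10, 3‑[2,4‑dihydroxy‑5‑methoxy‑3‑(prop‑2‑en‑1‑yl)phenyl]‑7‑hydroxy‑4H‑chromen‑4‑one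
Conditions: 3 M aq HCl/MeOH (1:4), 60 °C, 1–2 h
Reagents that add atoms: none
Why: Acid acetal solvolysis removes all three aryl MOM ethers, with formaldehyde trapped as dimethoxymethane, and the terminal allyl group is not protonated under these conditions, so no chroman or dihydrobenzofuran forms.

**Step 9**
Reactants: 10
Product: 11, piscisoflavone A, 3‑[2,4‑dihydroxy‑5‑methoxy‑3‑(3‑methylbut‑2‑en‑1‑yl)phenyl]‑7‑hydroxy‑4H‑chromen‑4‑one
Conditions: Grubbs II (5–10 mol %), 2‑methyl‑2‑butene (large excess)/CH2Cl2–THF, 40 °C, sealed tube, degassed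
Reagents that add atoms: 2‑methyl‑2‑butene, CC=C(C)C
Why: Olefin cross‑metathesis exchanges =CH2 for =CMe2; any crotyl by‑product re‑enters the cycle and funnels to the trisubstituted product, while the phenols and the trisubstituted electron‑poor chromone C2=C3 bond are spectators, and no stereoelement is created.

## Compound list
1 | 2,4‑dihydroxyacetophenone | CC(=O)c1ccc(O)cc1O | starting material
2 | 1‑[2‑hydroxy‑4‑(methoxymethoxy)phenyl]ethan‑1‑one | CC(=O)c1ccc(OCOC)cc1O | intermediate
3 | (E)‑3‑(dimethylamino)‑1‑[2‑hydroxy‑4‑(methoxymethoxy)phenyl]prop‑2‑en‑1‑one | CN(C)/C=C/C(=O)c1ccc(OCOC)cc1O | intermediate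
4 | 3‑iodo‑7‑(methoxymethoxy)‑4H‑chromen‑4‑one | COCOc1ccc2c(=O)c(I)coc2c1 | intermediate
5 | 4‑methoxyresorcinol | COc1ccc(O)cc1O | starting material
6 | 1‑methoxy‑2,4‑bis(methoxymethoxy)benzene | COc1ccc(OCOC)cc1OCOC | intermediate
7 | 1‑methoxy‑2,4‑bis(methoxymethoxy)‑3‑allylbenzene | COc1ccc(OCOC)c(CC=C)c1OCOC | intermediate
8 | 1‑bromo‑5‑methoxy‑2,4‑bis(methoxymethoxy)‑3‑allylbenzene | COc1cc(Br)c(OCOC)c(CC=C)c1OCOC | intermediate
9 | 3'‑allyl‑5'‑methoxy‑7,2',4'‑tris(methoxymethoxy)isoflavone | COc1cc(-c2coc3cc(OCOC)ccc3c2=O)c(OCOC)c(CC=C)c1OCOC | intermediate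
10 | 3'‑allyl‑7,2',4'‑trihydroxy‑5'‑methoxyisoflavone | COc1cc(-c2coc3cc(O)ccc3c2=O)c(O)c(CC=C)c1O | intermediate
11 | piscisoflavone A (achiral) | COc1cc(-c2coc3cc(O)ccc3c2=O)c(O)c(CC=C(C)C)c1O | target

## Summary
Total steps: 9.
Longest linear sequence: 6 steps.
The route is convergent. The B‑ring branch from compound 5 and the A/C‑ring branch from compound 1 are equally long and meet at the Negishi coupling.

Steps most likely to fail:
1. **Step 9, cross‑metathesis on the polar free triphenol.** The risks are poor solubility, allyl → propenyl isomerisation and incomplete conversion.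
   - Fallback: change the endgame by running the metathesis on the non‑polar protected bromide 8, which gives the 3‑prenyl aryl bromide.
   - The prenyl group is then carried through the Negishi coupling, and the route finishes with a mild MOM cleavage (p‑TsOH/MeOH or ZnBr2/n‑PrSH). The number of operations does not change.
2. **Step 7, lithiation/zincation and Negishi coupling.** The risks are allylic deprotonation, dehalogenation of 4 and homocoupling.
   - Fallback: avoid organolithium and zinc entirely by converting 8 to its pinacol boronate through Pd‑catalysed Miyaura borylation (B2pin2, Pd(dppf)Cl2, KOAc).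
   - The rings are then joined by Suzuki–Miyaura coupling with 4 (Pd(dppf)Cl2, Na2CO3, DME/H2O, 60 °C). The cost is one extra isolated intermediate.
3. **Step 6, regio‑ and chemoselective bromination of 7.** The risks are bromination next to OMe and attack at the alkene or the benzylic position.
   - Fallback: brominate 6 before any side chain is present, where the regiochemistry is the unambiguous 1,2,4‑trialkoxybenzene pattern.
   - Couple that bromide with 4 and deprotect to give 7,2',4'‑trihydroxy‑5'‑methoxyisoflavone.
   - C3' is the only position ortho to both B‑ring hydroxyls, which allows a late‑stage direct C‑prenylation (prenyl bromide/KOH, or 2‑methylbut‑3‑en‑2‑ol/BF3·OEt2). This variant is shorter, but O‑prenylation and A‑ring C‑prenylation compete, so the yield will be lower.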